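**Plan**

1. Retrosynthesis: the (R)-2-hydroxy-3-methylbut-3-enyl chain is traced back to a prenyl group. The ring A–prenyl and ring A–isobutyryl C–C bonds are cut next, then the b2–b3 bond of ring B, then the pyranone C3–CH2 bond to ring A, the acetonyl C–C bond and last the lactone.
2. Enabling feature: ring B (b1 bridge CH2, b2 OH, b3 acetyl, b4 OH, b5 CH3, b6 OCH3) is a fully substituted acetylphloroglucinol monomethyl ether. Its atoms b2–b1–b6–b5–b4–b3 plus the acetyl group are the chain of a 3,5,7-trioxo ester, which can be held folded as a 4-methoxy-2-pyranone (b2 = lactone C=O, b1 = C3, b6 = C4, b5 = C5, b4 = C6, b3 = side-chain CH2).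
3. Forward: the pyranone ring is closed first, ring A (as its tribenzyl ether) is joined to C3 by reductive benzylation, and O-methylation plus side-chain acetylation give the acetonylpyranone. Methoxide then turns the pyranone into ring B.
4. Ring A is debenzylated, C-acylated and C-prenylated. On the pentaacetate the prenyl group is epoxidised and isomerised to the allylic silyl ether, and methanolysis releases the target.
5. Stereochemistry: the single (R) centre is set by Shi epoxidation with the D-fructose-derived ketone. The isomerisation that follows breaks only the C–O bond at the tertiary carbon, so the configuration is kept.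

Key step: step 7

Remark on the chemistry: CIP analysis of the target (OH > isopropenyl > CH2Ar > H) gives (R) at the carbinol carbon; methyl 3-oxopentanoate, 1,3,5-tris(benzyloxy)benzene, the Hantzsch ester and the D-fructose-derived ketone are taken as purchased.

**Route**

Step 1
Reactants: 1 methyl 3-oxopentanoate; 2 N-methoxy-N-methylacetamide
Product: 4 methyl 4-methyl-3,5-dioxohexanoate, via dilithium dianion 3 (not isolated)
Conditions: LiN(iPr)2 (2.1 equiv), THF, −78 → 0 °C; then 2, −78 °C → rt; aq. HCl
Reagents that add atoms: N-methoxy-N-methylacetamide (2), CC(=O)N(C)OC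
Why: γ-Acylation of a β-keto ester dianion (Weinreb-type ketone synthesis), in which the γ-carbanion of 3 adds to the amide and the chelated tetrahedral adduct lasts until the acidic quench, so neither proton transfer to the acidic product nor double addition should intervene.

Step 2
Reactants: 4 methyl 4-methyl-3,5-dioxohexanoate
Product: 5 4-hydroxy-5,6-dimethyl-2H-pyran-2-one
Conditions: DBU (1.5 equiv), toluene, 80 °C; then aq. HCl
Reagents that add atoms: none
Why: Base-promoted lactonisation of a 3,5-dioxo ester, the C5 enolate oxygen attacking the ester carbon with loss of methanol, is the standard entry to 4-hydroxy-2-pyranones.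

Step 3
Reactants: 6 1,3,5-tris(benzyloxy)benzene
Product: 8 2,4,6-tris(benzyloxy)benzaldehyde, via aryl iminium salt 7 (not isolated)
Conditions: POCl3, DMF, 0 °C → rt; then H2O, rt → 60 °C
Reagents that add atoms: N,N-dimethylformamide, CN(C)C=O; water, O
Why: Vilsmeier–Haack formylation of a phloroglucinol triether, whose three equivalent positions are each activated by all three alkoxy groups, while the iminium ion 7 is deactivated against a second attack.

Step 4
Reactants: 5 4-hydroxy-5,6-dimethyl-2H-pyran-2-one; 8 2,4,6-tris(benzyloxy)benzaldehyde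
Product: 10 4-hydroxy-5,6-dimethyl-3-[2,4,6-tris(benzyloxy)benzyl]-2H-pyran-2-one, via alkylidene pyrandione 9 (not isolated)
Conditions: L-proline (20 mol %), Hantzsch ester (diethyl 2,6-dimethyl-1,4-dihydropyridine-3,5-dicarboxylate, 1.1 equiv), CH2Cl2, rt
Reagents that add atoms: none
Why: Organocatalytic three-component reductive alkylation (Knoevenagel condensation through the proline iminium ion, then conjugate hydride transfer from the Hantzsch ester), which should reduce 9 before a second pyranone can add and so avoid the methylene-bis(pyranone).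

Step 5
Reactants: 10 4-hydroxy-5,6-dimethyl-3-[2,4,6-tris(benzyloxy)benzyl]-2H-pyran-2-one
Product: 11 4-methoxy-5,6-dimethyl-3-[2,4,6-tris(benzyloxy)benzyl]-2H-pyran-2-one
Conditions: Me2SO4, K2CO3, acetone, reflux
Reagents that add atoms: dimethyl sulfate, COS(=O)(=O)OC
Why: O-Methylation of the pyranone anion with a hard electrophile under carbonate conditions is expected at the 4-oxygen, giving the 4-methoxy-2-pyranone and not the 2-methoxy-4-pyranone, and no other acidic OH is present.

Step 6
Reactants: 11 4-methoxy-5,6-dimethyl-3-[2,4,6-tris(benzyloxy)benzyl]-2H-pyran-2-one; 2 N-methoxy-N-methylacetamide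
Product: 13 4-methoxy-5-methyl-6-(2-oxopropyl)-3-[2,4,6-tris(benzyloxy)benzyl]-2H-pyran-2-one, via lithiated pyranone 12 (not isolated)
Conditions: LiN(iPr)2 (1.1 equiv), THF, −78 °C; then 2, −78 → −20 °C; cold dilute aq. HCl
Reagents that add atoms: N-methoxy-N-methylacetamide (2), CC(=O)N(C)OC
Why: Lateral (vinylogous) lithiation of the 6-methyl group gives the only carbonyl-conjugated anion available (C3 is blocked and the 5-methyl group is cross-conjugated), and acylation by the N-methoxy-N-methylamide stops at the chelated adduct, which shields the acidic acetonyl product until work-up.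

Step 7
Reactants: 13 4-methoxy-5-methyl-6-(2-oxopropyl)-3-[2,4,6-tris(benzyloxy)benzyl]-2H-pyran-2-one
Product: 15 1-[2,6-dihydroxy-4-methoxy-3-methyl-5-(2,4,6-tris(benzyloxy)benzyl)phenyl]ethan-1-one, via ring-opened trioxo ester 14 (not isolated)
Conditions: Mg(OMe)2 (4 equiv), MeOH, reflux; then cold aq. HCl
Reagents that add atoms: none
Why: Methoxide adds to the lactone carbonyl b2 and the ring opens to the magnesium enolate of trioxo ester 14, in which the carbanion b3 flanked by the two ketones attacks the ester carbon b2, methoxide leaves and the cyclic triketone enolises to the arene. The closest known reaction type is the base-induced recyclisation of 6-(2-oxoalkyl)-4-methoxy-2-pyranones to acylphloroglucinol monomethyl ethers, a Claisen (Dieckmann-type) condensation of a 3,5,7-trioxo ester. Ring B closes in the 6-exo-trig mode, the ester C=O lying outside the ring that the new b2–b3 bond completes. No stereocentre is formed. The step needs Claisen closure to win over aldol closure and over retro-Claisen loss of the acetyl group: the cis arrangement of ester and diketone arm across the former C3=C4 bond, inherited from the lactone, keeps b2 within reach of b3, an aldol closure would have to pass through the fully substituted vinylic carbon b1 and could not aromatise, and chelation of the β-diketone by divalent magnesium shields it from methoxide.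

Step 8
Reactants: 15 1-[2,6-dihydroxy-4-methoxy-3-methyl-5-(2,4,6-tris(benzyloxy)benzyl)phenyl]ethan-1-one
Product: 16 1-[2,6-dihydroxy-4-methoxy-3-methyl-5-(2,4,6-trihydroxybenzyl)phenyl]ethan-1-one
Conditions: H2 (1 atm), 10% Pd/C, EtOAc–MeOH, rt
Reagents that add atoms: none
Why: Hydrogenolysis of aryl benzyl ethers over Pd/C, under which the diarylmethane C–C bonds, the aryl methyl ether and the hydrogen-bonded aryl ketone should not be reduced.

Step 9
Reactants: 16 1-[2,6-dihydroxy-4-methoxy-3-methyl-5-(2,4,6-trihydroxybenzyl)phenyl]ethan-1-one; 17 isobutyryl chloride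
Product: 18 1-[3-(3-acetyl-2,4-dihydroxy-6-methoxy-5-methylbenzyl)-2,4,6-trihydroxyphenyl]-2-methylpropan-1-one
Conditions: AlCl3 (6 equiv), PhNO2–CH2Cl2, 0 °C → rt; then ice-cold aq. HCl
Reagents that add atoms: isobutyryl chloride (17), CC(C)C(Cl)=O
Why: Friedel–Crafts C-acylation of a C-alkylphloroglucinol, in which ring B offers no free carbon, the two free positions of ring A are equivalent and the first acyl group deactivates ring A against a second.

Step 10
Reactants: 18 1-[3-(3-acetyl-2,4-dihydroxy-6-methoxy-5-methylbenzyl)-2,4,6-trihydroxyphenyl]-2-methylpropan-1-one; 19 prenyl bromide (1-bromo-3-methylbut-2-ene)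
Product: 20 1-[3-(3-acetyl-2,4-dihydroxy-6-methoxy-5-methylbenzyl)-2,4,6-trihydroxy-5-(3-methylbut-2-en-1-yl)phenyl]-2-methylpropan-1-one
Conditions: 10% aq. KOH, 0 °C, 19 (1.0 equiv) added slowly; then aq. HCl
Reagents that add atoms: prenyl bromide (19), CC(C)=CCBr
Why: C-Alkylation of an acylphloroglucinol phenoxide in water, where solvation of the oxygens favours attack through carbon and the one remaining aromatic CH of ring A is the only site at which C-alkylation restores aromaticity.

Step 11
Reactants: 20 the prenylated pentaphenol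
Product: 21 pentaacetate of 20 (all five phenolic OH as OAc)
Conditions: Ac2O, pyridine, DMAP (cat.), 0 °C → rt
Reagents that add atoms: acetic anhydride, CC(=O)OC(C)=O
Why: Exhaustive O-acetylation with nucleophilic catalysis by DMAP masks every phenol that could otherwise be oxidised or open the epoxide of the next step by 5-exo or 6-endo attack.

Step 12
Reactants: 21 pentaacetate of 20
Product: 22 (R)-epoxide pentaacetate (as 21 but with the side chain [(2R)-3,3-dimethyloxiran-2-yl]methyl)
Conditions: D-fructose-derived Shi ketone (1,2:4,5-di-O-isopropylidene-β-D-erythro-2,3-hexodiulo-2,6-pyranose, 3 equiv), Oxone (2KHSO5·KHSO4·K2SO4), NaHCO3, Bu4NHSO4 (cat.), MeCN–aq. Na2EDTA, pH 7–8, 0 °C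
Reagents that add atoms: potassium peroxymonosulfate (KHSO5 of Oxone), [K+].[O-]S(=O)(=O)OO
Why: Shi asymmetric epoxidation of the trisubstituted prenyl alkene, in which the dioxirane of the D-fructose-derived ketone delivers oxygen through the spiro transition state to the face that gives the (R)-epoxide (the same sense as for trans-disubstituted and other trisubstituted alkenes), and the bicarbonate-buffered variant with excess ketone should leave the aryl acetates intact.

Step 13
Reactants: 22 (R)-epoxide pentaacetate
Product: 23 (R)-allyl silyl ether pentaacetate (as 21 but with the side chain (2R)-3-methyl-2-(trimethylsilyloxy)but-3-en-1-yl)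
Conditions: Me3SiOSO2CF3 (1.2 equiv), DBU (1.5 equiv), toluene, 0 °C → rt
Reagents that add atoms: trimethylsilyl trifluoromethanesulfonate, C[Si](C)(C)OS(=O)(=O)C(F)(F)F
Why: Silyl triflate/amidine isomerisation of a 2,2-dimethyl-3-alkyloxirane to an allyl silyl ether, in which O-silylation opens the epoxide at the tertiary carbon and DBU removes a methyl proton, so the isopropenyl carbinol ether forms while the C–O bond at the stereocentre stays intact and (R) is retained.

Step 14
Reactants: 23 (R)-allyl silyl ether pentaacetate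
Product: 24 1-[3-(3-acetyl-2,4-dihydroxy-6-methoxy-5-methylbenzyl)-2,4,6-trihydroxy-5-[(2R)-2-hydroxy-3-methylbut-3-en-1-yl]phenyl]-2-methylpropan-1-one (CNP0162925.1)
Conditions: K2CO3 (6 equiv), MeOH, argon, 0 °C → rt; then dilute aq. HCl to pH 5, 0 °C
Reagents that add atoms: none
Why: Carbonate-mediated methanolysis cleaves the five aryl acetates and the trimethylsilyl ether without touching the allylic alcohol, the alkene or the ketones, and no electrophilic site remains for the liberated phenoxides.

**Compound list**

1 | methyl 3-oxopentanoate | CCC(=O)CC(=O)OC | starting material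
2 | N-methoxy-N-methylacetamide | CC(=O)N(C)OC | starting material
3 | dilithium dianion of methyl 3-oxopentanoate | [Li+].[Li+].C[CH-]C([O-])=CC(=O)OC | intermediate (not isolated)
4 | methyl 4-methyl-3,5-dioxohexanoate | CC(=O)C(C)C(=O)CC(=O)OC | intermediate
5 | 4-hydroxy-5,6-dimethyl-2H-pyran-2-one | CC1=C(C)C(O)=CC(=O)O1 | intermediate
6 | 1,3,5-tris(benzyloxy)benzene | c1ccc(COc2cc(OCc3ccccc3)cc(OCc3ccccc3)c2)cc1 | starting material
7 | N-[2,4,6-tris(benzyloxy)benzylidene]-N-methylmethanaminium dichlorophosphate | C[N+](C)=Cc1c(OCc2ccccc2)cc(OCc2ccccc2)cc1OCc1ccccc1.[O-]P(=O)(Cl)Cl | intermediate (not isolated)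
8 | 2,4,6-tris(benzyloxy)benzaldehyde | O=Cc1c(OCc2ccccc2)cc(OCc2ccccc2)cc1OCc1ccccc1 | intermediate
9 | 5,6-dimethyl-3-[2,4,6-tris(benzyloxy)benzylidene]-2H-pyran-2,4(3H)-dione | CC1=C(C)C(=O)C(=Cc2c(OCc3ccccc3)cc(OCc3ccccc3)cc2OCc2ccccc2)C(=O)O1 | intermediate (not isolated)
10 | 4-hydroxy-5,6-dimethyl-3-[2,4,6-tris(benzyloxy)benzyl]-2H-pyran-2-one | CC1=C(C)C(O)=C(Cc2c(OCc3ccccc3)cc(OCc3ccccc3)cc2OCc2ccccc2)C(=O)O1 | intermediate
11 | 4-methoxy-5,6-dimethyl-3-[2,4,6-tris(benzyloxy)benzyl]-2H-pyran-2-one | CC1=C(C)C(OC)=C(Cc2c(OCc3ccccc3)cc(OCc3ccccc3)cc2OCc2ccccc2)C(=O)O1 | intermediate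
12 | 6-lithiomethyl derivative of 11 (delocalised trienolate) | [Li+].[CH2-]C1=C(C)C(OC)=C(Cc2c(OCc3ccccc3)cc(OCc3ccccc3)cc2OCc2ccccc2)C(=O)O1 | intermediate (not isolated)
13 | 4-methoxy-5-methyl-6-(2-oxopropyl)-3-[2,4,6-tris(benzyloxy)benzyl]-2H-pyran-2-one | CC(=O)CC1=C(C)C(OC)=C(Cc2c(OCc3ccccc3)cc(OCc3ccccc3)cc2OCc2ccccc2)C(=O)O1 | intermediate (key-step precursor)
14 | methyl (2E)-3-methoxy-4-methyl-5,7-dioxo-2-[2,4,6-tris(benzyloxy)benzyl]oct-2-enoate (present as its magnesium enolate) | COC(=O)/C(Cc1c(OCc2ccccc2)cc(OCc2ccccc2)cc1OCc1ccccc1)=C(OC)\C(C)C(=O)CC(C)=O | intermediate (not isolated)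
15 | 1-[2,6-dihydroxy-4-methoxy-3-methyl-5-(2,4,6-tris(benzyloxy)benzyl)phenyl]ethan-1-one | CC(=O)c1c(O)c(C)c(OC)c(Cc2c(OCc3ccccc3)cc(OCc3ccccc3)cc2OCc2ccccc2)c1O | intermediate (key-step product)
16 | 1-[2,6-dihydroxy-4-methoxy-3-methyl-5-(2,4,6-trihydroxybenzyl)phenyl]ethan-1-one | CC(=O)c1c(O)c(C)c(OC)c(Cc2c(O)cc(O)cc2O)c1O | intermediate
17 | isobutyryl chloride | CC(C)C(Cl)=O | starting material
18 | 1-[3-(3-acetyl-2,4-dihydroxy-6-methoxy-5-methylbenzyl)-2,4,6-trihydroxyphenyl]-2-methylpropan-1-one | CC(=O)c1c(O)c(C)c(OC)c(Cc2c(O)cc(O)c(C(=O)C(C)C)c2O)c1O | intermediate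
19 | prenyl bromide (1-bromo-3-methylbut-2-ene) | CC(C)=CCBr | starting material
20 | 1-[3-(3-acetyl-2,4-dihydroxy-6-methoxy-5-methylbenzyl)-2,4,6-trihydroxy-5-(3-methylbut-2-en-1-yl)phenyl]-2-methylpropan-1-one | CC(=O)c1c(O)c(C)c(OC)c(Cc2c(O)c(CC=C(C)C)c(O)c(C(=O)C(C)C)c2O)c1O | intermediate
21 | pentaacetate of 20 | CC(=O)c1c(OC(C)=O)c(C)c(OC)c(Cc2c(OC(C)=O)c(CC=C(C)C)c(OC(C)=O)c(C(=O)C(C)C)c2OC(C)=O)c1OC(C)=O | intermediate
22 | pentaacetate with the side chain [(2R)-3,3-dimethyloxiran-2-yl]methyl | CC(=O)c1c(OC(C)=O)c(C)c(OC)c(Cc2c(OC(C)=O)c(C[C@H]3OC3(C)C)c(OC(C)=O)c(C(=O)C(C)C)c2OC(C)=O)c1OC(C)=O | intermediate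
23 | pentaacetate with the side chain (2R)-3-methyl-2-(trimethylsilyloxy)but-3-en-1-yl | CC(=O)c1c(OC(C)=O)c(C)c(OC)c(Cc2c(OC(C)=O)c(C[C@@H](O[Si](C)(C)C)C(C)=C)c(OC(C)=O)c(C(=O)C(C)C)c2OC(C)=O)c1OC(C)=O | intermediate
24 | 1-[3-(3-acetyl-2,4-dihydroxy-6-methoxy-5-methylbenzyl)-2,4,6-trihydroxy-5-[(2R)-2-hydroxy-3-methylbut-3-en-1-yl]phenyl]-2-methylpropan-1-one | C=C(C)[C@H](O)Cc1c(O)c(Cc2c(O)c(C(C)=O)c(O)c(C)c2OC)c(O)c(C(=O)C(C)C)c1O | target

**Count and risks**

Total step count: 14. Longest linear sequence: 13 steps (steps 1, 2 and 4 to 14, from methyl 3-oxopentanoate); step 3 is the one-step side branch.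

Steps most likely to fail:

Step 13. The silyl-activated epoxide may divert into a 1,2-hydride shift (semipinacol path to the saturated ketone), and the amidine may induce acyl transfer from the aryl acetates instead of clean methyl deprotonation. The fallback sets out from 21 and bypasses steps 12 and 13. Schenck ene photooxygenation (O2, tetraphenylporphyrin, visible light, CH2Cl2, 0 °C) should give the racemic secondary allylic hydroperoxide pentaacetate F1 beside its tertiary regioisomer. Ac2O, pyridine and DMAP (Kornblum–DeLaMare-type dehydration) should convert it into the enone pentaacetate F2; the tertiary hydroperoxide cannot dehydrate and would be removed by chromatography. Corey–Bakshi–Shibata reduction with the (S)-2-methyl-oxazaborolidine and catecholborane (toluene, −78 °C), the isopropenyl group acting as the larger substituent, should then give the (R)-allylic alcohol pentaacetate F3. Methanolysis of F3 under the conditions of step 14 returns to the route at 24.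

Step 10. O-Alkylation, dearomatising C-alkylation of the fully substituted ring B and double alkylation may compete with attack at the single free carbon of ring A. The fallback sets out from 18 and uses a Friedel–Crafts prenylation with 2-methylbut-3-en-2-ol and BF3·OEt2 in dioxane at rt. The prenyl cation can substitute only an aromatic C–H, and the only one present is on ring A. This gives 20 directly, so no further compound arises (F0), and the route is rejoined at 20.

Step 9. The strong Lewis acid may heterolyse the ring A–CH2 bond (retro-Friedel–Crafts transfer of the benzyl unit, scrambling of the methylene bridge) or drive O-acylation and double acylation. The fallback sets out from 16 and uses a Houben–Hoesch reaction: isobutyronitrile, ZnCl2 and HCl gas in Et2O at 0 °C should precipitate the ketiminium chloride F4, which cannot react a second time. Hydrolysis of F4 in hot water returns to the route at 18.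

Further compounds
F1 | step 13 | racemic pentaacetate with the side chain 2-hydroperoxy-3-methylbut-3-en-1-yl | CC(=O)c1c(OC(C)=O)c(C)c(OC)c(Cc2c(OC(C)=O)c(CC(OO)C(C)=C)c(OC(C)=O)c(C(=O)C(C)C)c2OC(C)=O)c1OC(C)=O
F2 | step 13 | pentaacetate with the side chain 3-methyl-2-oxobut-3-en-1-yl | CC(=O)c1c(OC(C)=O)c(C)c(OC)c(Cc2c(OC(C)=O)c(CC(=O)C(C)=C)c(OC(C)=O)c(C(=O)C(C)C)c2OC(C)=O)c1OC(C)=O
F3 | step 13 | pentaacetate with the side chain (2R)-2-hydroxy-3-methylbut-3-en-1-yl | CC(=O)c1c(OC(C)=O)c(C)c(OC)c(Cc2c(OC(C)=O)c(C[C@@H](O)C(C)=C)c(OC(C)=O)c(C(=O)C(C)C)c2OC(C)=O)c1OC(C)=O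
F0 | step 10 | none | none
F4 | step 9 | ketiminium chloride of 18 (C=NH2+ in place of the isobutyryl C=O) | CC(=O)c1c(O)c(C)c(OC)c(Cc2c(O)cc(O)c(C(=[NH2+])C(C)C)c2O)c1O.[Cl-]
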